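**Retrosynthetic overview**
1. Ring C is opened at O1–C2 (retro oxa-Michael, the reverse of the chalcone isomerase reaction). This leads from schizolaenone C back to the fully unprotected 3'-geranyl-2',4',6',3,5-pentahydroxychalcone. The forward closure is the last step and fixes C2 (S) and the 6- versus 8-geranyl regiochemistry in one catalytic event.
2. The Cα=Cβ bond of the chalcone is cut to 3-geranylphloracetophenone and 3,5-dihydroxybenzaldehyde (Claisen–Schmidt, no protecting groups).
3. The aryl–CH2 bond is cut to phloracetophenone and geranyl bromide (prenyltransferase-like C-alkylation of the phloroglucinol nucleus).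
4. Ring order: rings A and B are bought as arenes. Ring C is the only ring built, and it is built last.

Assumption: the sense of induction is taken from intermolecular additions to chalcones, where the quinine-derived thiourea serves the Re face of C-β and the quinidine-derived one the Si face; the first run is checked by chiral HPLC and circular dichroism (2S: negative band near 290 nm, positive near 330 nm), and if the sense is reversed the equally commercial quinine-derived pseudoenantiomer is used with nothing else changed.

**Route**

Step 1
Reactants: 1 phloracetophenone (2,4,6-trihydroxyacetophenone); 2 geranyl bromide ((2E)-1-bromo-3,7-dimethylocta-2,6-diene)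
Product: 3 3-geranylphloracetophenone (1-{3-[(2E)-3,7-dimethylocta-2,6-dien-1-yl]-2,4,6-trihydroxyphenyl}ethan-1-one)
Conditions: 1 (dried, 1.5 equiv), 2 (1.0 equiv), K2CO3 (1.0 equiv), acetone, reflux, 6 h, N2
Reagents that add atoms: none
Why: Phenolate C-alkylation (SN2): the mono-potassium salt of the vinylogous acid 1 behaves as a 1,3-dicarbonyl-type ambident nucleophile that attacks the primary allylic bromide through ring carbon C3 and rearomatises by tautomerisation, the E-alkene is kept because only the CH2–Br carbon is touched, excess cheap 1 holds back double alkylation, and no stereocenter is formed.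

Step 2
Reactants: 3 3-geranylphloracetophenone; 4 3,5-dihydroxybenzaldehyde
Product: 6 (E)-3'-geranyl-2',4',6',3,5-pentahydroxychalcone, via racemic aldol adduct 5 (not isolated)
Conditions: 4 (1.2 equiv), KOH (50% aq, 25 equiv), degassed EtOH, Ar, dark, 0 °C to rt, 48 h; poured into ice-cold 2 N HCl to pH 3; EtOAc; rapid SiO2 (hexane/EtOAc, 0.1% AcOH) to remove any flavanone
Reagents that add atoms: none
Why: Claisen–Schmidt aldol condensation with E1cB loss of water from 5: the two phenoxides of 4 are meta to the formyl group and cannot quench its electrophilicity, concentrated KOH reaches the small enolate fraction of the polyanion of 3 and also holds the product as the ring-open chalcone polyanion, the fast cold quench frees 6 in the acidic window where it does not cyclise, the new alkene is E on thermodynamic grounds, and no stereocenter survives.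

Step 3
Reactants: 6 (E)-3'-geranyl-2',4',6',3,5-pentahydroxychalcone
Product: 7 schizolaenone C ((2S)-6-geranyl-5,7,3',5'-tetrahydroxyflavanone)
Conditions: N-[3,5-bis(trifluoromethyl)phenyl]-N'-[(9R)-6'-methoxycinchonan-9-yl]thiourea (quinidine-derived, C29H28F6N4OS, 20 mol %), dry PhMe/2-MeTHF 3:1 (0.05 molar), −20 °C, 72 h, dark; cold 10% citric acid wash; SiO2
Reagents that add atoms: none
Why: Proposed new method: a chalcone-isomerase-like 6-endo-trig intramolecular oxa-Michael addition in which the thiourea N–H pair binds the free lone pair of the enone carbonyl as an oxyanion hole while the quinuclidine deprotonates the acidic, unhindered 6'-OH, so the ion-paired phenoxide adds to the Si face of C-β and sets C2 as (S); the 2'-OH is pressed by the geranyl CH2 into the strong chelate with C=O and is shielded from the bulky catalyst, which biases closure to the 6-geranyl over the 8-geranyl isomer (the prenyl analogue already leans this way without catalyst), the retained 5-OH to O=C4 chelate makes closure effectively irreversible at −20 °C so C2 is not scrambled, and the closest known reaction type is the cinchona-thiourea-catalysed enantioselective oxa-Michael cyclisation of mono-2'-hydroxychalcones and their α-ester-activated analogues.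

**Compound list**
1 | phloracetophenone (2,4,6-trihydroxyacetophenone) | CC(=O)c1c(O)cc(O)cc1O | starting material
2 | geranyl bromide ((2E)-1-bromo-3,7-dimethylocta-2,6-diene) | CC(C)=CCC/C(C)=C/CBr | starting material
3 | 3-geranylphloracetophenone | CC(C)=CCC/C(C)=C/Cc1c(O)cc(O)c(C(C)=O)c1O | intermediate
4 | 3,5-dihydroxybenzaldehyde | O=Cc1cc(O)cc(O)c1 | starting material
5 | racemic aldol adduct, 1-(3-geranyl-2,4,6-trihydroxyphenyl)-3-(3,5-dihydroxyphenyl)-3-hydroxypropan-1-one | CC(C)=CCC/C(C)=C/Cc1c(O)cc(O)c(C(=O)CC(O)c2cc(O)cc(O)c2)c1O | intermediate
6 | (E)-3'-geranyl-2',4',6',3,5-pentahydroxychalcone | CC(C)=CCC/C(C)=C/Cc1c(O)cc(O)c(C(=O)/C=C/c2cc(O)cc(O)c2)c1O | intermediate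
7 | schizolaenone C, (2S)-2-(3,5-dihydroxyphenyl)-6-[(2E)-3,7-dimethylocta-2,6-dien-1-yl]-5,7-dihydroxy-2,3-dihydro-4H-chromen-4-one | CC(C)=CCC/C(C)=C/Cc1c(O)cc2c(c1O)C(=O)C[C@@H](c1cc(O)cc(O)c1)O2 | target

**Totals and risks**
Total step count: 3. Longest linear sequence: 3 (1 to 3 to 6 to 7).

Highest risk, step 3. The catalyst must beat the racemic background closure, and it must pick 6'-OH over 2'-OH on a substrate with five free phenols. The fallback gives up catalyst control. It sets out from 6 and comes back at 7.
- Compound 6 is closed with NaOAc in refluxing EtOH to a mixture of racemic schizolaenone C F1 and racemic 8-geranyl-5,7,3',5'-tetrahydroxyflavanone F2.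
- The two regioisomers are separated on silica.
- F1 is resolved on an amylose tris(3,5-dimethylphenylcarbamate) column into 7 and (2R)-schizolaenone C F3.
- F2 and F3 are reopened with cold 50% KOH and quenched into cold acid, which returns them to 6 for the next pass.

Second, step 2. The polyanion of 3 may enolise too poorly, or the polyphenolates may oxidise. The fallback masks the phenols. It sets out from 3 and 4 and comes back at 6.
- Compound 3 with MOMCl (2.2 equiv) and DIPEA in CH2Cl2 gives 1-[3-geranyl-2-hydroxy-4,6-bis(methoxymethoxy)phenyl]ethanone F4.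
- Compound 4 gives 3,5-bis(methoxymethoxy)benzaldehyde F5 in the same way.
- KOH in aqueous EtOH joins them to 3'-geranyl-2'-hydroxy-4',6',3,5-tetrakis(methoxymethoxy)chalcone F6.
- Catalytic concentrated HCl in MeOH at 40 °C strips all four acetals to give 6.
- A brief cold KOH treatment and acid quench reopens any flavanone formed in the acid step.
- It does not matter which ortho hydroxyl stays free in F4, because every acetal is removed before ring closure.

Third, step 1. O-alkylation and double alkylation can cut the yield. The fallback replaces SN2 alkylation by π-allyl chemistry. It sets out from 1 and comes back at 3.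
- Geraniol with ClCO2Me and pyridine gives geranyl methyl carbonate F7.
- F7 reacts with 1 under Pd(PPh3)4 (zerovalent palladium, 3 mol %) in THF at rt.
- O-geranylation is reversible under palladium, so material funnels to the C-geranyl product at the unhindered allyl terminus, and no external base is present.

**Further compounds**
F1 | step 3 | racemic schizolaenone C | CC(C)=CCC/C(C)=C/Cc1c(O)cc2c(c1O)C(=O)CC(c1cc(O)cc(O)c1)O2
F2 | step 3 | racemic 8-geranyl-5,7,3',5'-tetrahydroxyflavanone | CC(C)=CCC/C(C)=C/Cc1c(O)cc(O)c2c1OC(c1cc(O)cc(O)c1)CC2=O
F3 | step 3 | (2R)-schizolaenone C | CC(C)=CCC/C(C)=C/Cc1c(O)cc2c(c1O)C(=O)C[C@H](c1cc(O)cc(O)c1)O2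
F4 | step 2 | 1-[3-geranyl-2-hydroxy-4,6-bis(methoxymethoxy)phenyl]ethanone | CC(C)=CCC/C(C)=C/Cc1c(OCOC)cc(OCOC)c(C(C)=O)c1O
F5 | step 2 | 3,5-bis(methoxymethoxy)benzaldehyde | O=Cc1cc(OCOC)cc(OCOC)c1
F6 | step 2 | 3'-geranyl-2'-hydroxy-4',6',3,5-tetrakis(methoxymethoxy)chalcone | CC(C)=CCC/C(C)=C/Cc1c(OCOC)cc(OCOC)c(C(=O)/C=C/c2cc(OCOC)cc(OCOC)c2)c1O
F7 | step 1 | geranyl methyl carbonate | CC(C)=CCC/C(C)=C/COC(=O)OC
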